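**Retrosynthetic overview**
- Target 21 ← the only ring, the 1,2-dioxane, is closed last by forming the C6–O bond: a chiral-acid-catalysed Markovnikov addition of the C3 hydroperoxide to the C6 ethylidene (new step).
- Hydroperoxy acid 20 ← C3–O bond by amine-catalysed peroxy-Michael addition of a masked H2O2 (17) to enal 15, then Pinnick oxidation and unmasking.
- Enal 15 ← cross-metathesis of triene 13 ← Wittig ethylidenation of ketone 11.
- Ketone 11 ← ester 6 (C6–C14, two Cu-catalysed conjugate additions starting from ethyl sorbate) + bromide 8 (C2–C5, Cu-catalysed allylic alkylation).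

Assumption: each chiral ligand or catalyst named in steps 1–9 induces the sense known for its substrate class; if a rotation or NMR check shows the opposite sense, its antipode is used. In step 11 the same check establishes the sense on the first run. The ethylidene alkene is carried as an E/Z mixture.

Step 1
Reactants: 1 ethyl (2E,4E)-hexa-2,4-dienoate; 2 butylmagnesium bromide
Product: 3 ethyl (3E,5S)-5-methylnon-3-enoate
Conditions: CuBr·SMe2 (5 mol %), reversed Josiphos (5 mol %), CH2Cl2, −70 °C; then 1 M HCl
Reagents that add atoms: none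
Why: Cu-catalysed asymmetric 1,6-conjugate addition of a Grignard reagent to a dienoate; the chiral copper–diphosphine complex delivers butyl to one face of the δ-carbon (sets C10 as S) and α-protonation leaves the E β,γ-alkene.

Step 2
Reactants: 3 ethyl (3E,5S)-5-methylnon-3-enoate
Product: 4 ethyl (2E,5S)-5-methylnon-2-enoate
Conditions: DBU (0.5 equiv), CH2Cl2, 25 °C
Reagents that add atoms: none
Why: Base-mediated alkene isomerisation through the dienolate into conjugation (thermodynamic control); the C5 stereocenter is not deprotonated.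

Step 3
Reactants: 4 ethyl (2E,5S)-5-methylnon-2-enoate; 5 ethylmagnesium bromide
Product: 6 ethyl (3S,5S)-3-ethyl-5-methylnonanoate
Conditions: CuBr·SMe2 (1 mol %), (S,R)-Josiphos (1.2 mol %), t-BuOMe, −75 °C; then 1 M HCl
Reagents that add atoms: none
Why: Cu/Josiphos-catalysed asymmetric 1,4-conjugate addition of a Grignard reagent to an enoate; ligand control sets C8 as S, syn to the C10 methyl.

Step 4
Reactants: 7 (E)-1,4-dibromobut-2-ene; 5 ethylmagnesium bromide
Product: 8 (3R)-3-(bromomethyl)pent-1-ene
Conditions: CuBr·SMe2 (1 mol %), (S,S)-Taniaphos (1.2 mol %), CH2Cl2, −75 °C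
Reagents that add atoms: none
Why: Cu-catalysed asymmetric allylic alkylation (SN2′) of a symmetric allylic dibromide; the catalyst sets the ethyl-bearing carbon (future C4) and leaves a vinyl and a CH2Br handle.

Step 5
Reactants: 6 ethyl (3S,5S)-3-ethyl-5-methylnonanoate; 8 (3R)-3-(bromomethyl)pent-1-ene
Product: 11 (3S,7S,9S)-3,7-diethyl-9-methyltridec-1-en-5-one, via Weinreb amide 9 (not isolated), via Grignard reagent 10 (not isolated)
Conditions: MeNH(OMe)·HCl, i-PrMgCl, THF, −20 °C; then 10 (from 8, Mg, THF, 0–25 °C, used at once), 0 °C; 1 M HCl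
Reagents that add atoms: none
Why: One-pot ester-to-Weinreb-amide conversion followed by Grignard acylation; the chelated tetrahedral intermediate prevents over-addition, and both stereocenters are β to the carbonyl so cannot epimerise.

Step 6
Reactants: 11 (3S,7S,9S)-3,7-diethyl-9-methyltridec-1-en-5-one; 12 ethyltriphenylphosphonium bromide
Product: 13 (3S,7S,9S)-3,7-diethyl-5-ethylidene-9-methyltridec-1-ene
Conditions: KOt-Bu, toluene, 0 → 90 °C
Reagents that add atoms: none
Why: Wittig olefination with a non-stabilised ylide installs the two carbons of the future C6 ethyl group; the E/Z ratio is irrelevant because this alkene becomes sp3 in step 11.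

Step 7
Reactants: 13 (3S,7S,9S)-3,7-diethyl-5-ethylidene-9-methyltridec-1-ene; 14 (E)-but-2-enal
Product: 15 (2E,4S,8S,10S)-4,8-diethyl-6-ethylidene-10-methyltetradec-2-enal
Conditions: second-generation Hoveyda–Grubbs catalyst (5 mol %), 14 (5 equiv), CH2Cl2, 40 °C
Reagents that add atoms: none
Why: Olefin cross-metathesis; only the terminal vinyl reacts, the trisubstituted ethylidene is inert (ethylidene exchange with crotonaldehyde is degenerate), and the E-enal is favoured.

Step 8
Reactants: 16 2,3-dimethylbut-2-ene
Product: 17 2-hydroperoxy-2-methoxypropane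
Conditions: O3, MeOH/CH2Cl2, −78 °C
Reagents that add atoms: ozone O=[O+][O-]; methanol CO
Why: Ozonolysis in methanol; the Criegee carbonyl oxide is trapped by MeOH to give the α-methoxy hydroperoxide, a mono-protected hydrogen peroxide.

Step 9
Reactants: 15 (2E,4S,8S,10S)-4,8-diethyl-6-ethylidene-10-methyltetradec-2-enal; 17 2-hydroperoxy-2-methoxypropane
Product: 18 (3S,4S,8S,10S)-4,8-diethyl-6-ethylidene-3-[(2-methoxypropan-2-yl)peroxy]-10-methyltetradecanal
Conditions: (S)-2-[bis(3,5-bis(trifluoromethyl)phenyl)(trimethylsilyloxy)methyl]pyrrolidine (20 mol %), PhCO2H (20 mol %), toluene, −20 °C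
Reagents that add atoms: none
Why: Iminium-catalysed asymmetric peroxy-Michael addition (β-peroxidation of an enal); the diarylprolinol ether shields one face of the E-iminium so the hydroperoxide adds to C3 from the open face (3S), and the acid co-catalyst protonates the enamine before it can close to an epoxide.

Step 10
Reactants: 18 (3S,4S,8S,10S)-4,8-diethyl-6-ethylidene-3-[(2-methoxypropan-2-yl)peroxy]-10-methyltetradecanal
Product: 20 (3S,4S,8S,10S)-4,8-diethyl-6-ethylidene-3-hydroperoxy-10-methyltetradecanoic acid, via peroxyketal acid 19 (not isolated)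
Conditions: NaClO2, NaH2PO4, 2-methylbut-2-ene, t-BuOH/H2O, 0 °C; then AcOH/THF/H2O, 25 °C
Reagents that add atoms: sodium chlorite [Na+].[O-]Cl=O
Why: Pinnick oxidation (mildly acidic, so no β-elimination of the peroxide; the scavenger protects the alkene) followed by acid hydrolysis of the peroxyketal to the free hydroperoxide; no stereocenter is touched.

Step 11
Reactants: 20 (3S,4S,8S,10S)-4,8-diethyl-6-ethylidene-3-hydroperoxy-10-methyltetradecanoic acid
Product: 21 2-[(3S,4S,6S)-4,6-diethyl-6-[(2S,4S)-2-ethyl-4-methyloctyl]-1,2-dioxan-3-yl]acetic acid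
Conditions: IDPi Brønsted acid (confined imidodiphosphorimidate, 3,3′-diaryl BINOL backbones, N-triflyl core; 5 mol %; enantiomer chosen for the 6S configuration of 21), cyclohexane/CHCl3 4:1, 35 °C
Reagents that add atoms: none
Why: Proposed new method: the confined chiral acid protonates the ethylidene CH carbon (Markovnikov) while its basic oxygen hydrogen-bonds the OOH group, so the C6 cation is captured inside the chiral ion pair by the distal hydroperoxide oxygen through a six-membered chair-like transition state (C4 ethyl equatorial, C3 CH2CO2H axial, both fixed beforehand); the catalyst pocket decides which face of trigonal C6 is attacked, placing the small ethyl equatorial and the branched chain axial (6S), and the E and Z isomers converge because the geometry is lost at the new CH2; the hydroperoxide (α-effect, six-membered ring) should outcompete the carboxylic acid (seven-membered ring); the closest known reactions are the confined-acid-catalysed asymmetric intramolecular hydroalkoxylation of unactivated alkenes with alcohol nucleophiles and the racemic mercuric-salt- or halonium-mediated cyclisation of unsaturated hydroperoxides to 1,2-dioxanes.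

**Compound list**
1 | ethyl (2E,4E)-hexa-2,4-dienoate (ethyl sorbate) | C/C=C/C=C/C(=O)OCC | starting material
2 | butylmagnesium bromide | CCCC[Mg]Br | starting material
3 | ethyl (3E,5S)-5-methylnon-3-enoate | CCCC[C@H](C)/C=C/CC(=O)OCC | intermediate
4 | ethyl (2E,5S)-5-methylnon-2-enoate | CCCC[C@H](C)C/C=C/C(=O)OCC | intermediate
5 | ethylmagnesium bromide | CC[Mg]Br | starting material
6 | ethyl (3S,5S)-3-ethyl-5-methylnonanoate | CCCC[C@H](C)C[C@H](CC)CC(=O)OCC | intermediate
7 | (E)-1,4-dibromobut-2-ene | BrC/C=C/CBr | starting material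
8 | (3R)-3-(bromomethyl)pent-1-ene | BrC[C@H](CC)C=C | intermediate
9 | (3S,5S)-3-ethyl-N-methoxy-N,5-dimethylnonanamide | CCCC[C@H](C)C[C@H](CC)CC(=O)N(C)OC | intermediate
10 | [(2R)-2-ethylbut-3-en-1-yl]magnesium bromide | Br[Mg]C[C@H](CC)C=C | intermediate
11 | (3S,7S,9S)-3,7-diethyl-9-methyltridec-1-en-5-one | CCCC[C@H](C)C[C@H](CC)CC(=O)C[C@H](CC)C=C | intermediate
12 | ethyltriphenylphosphonium bromide | CC[P+](c1ccccc1)(c1ccccc1)c1ccccc1.[Br-] | starting material
13 | (3S,7S,9S)-3,7-diethyl-5-ethylidene-9-methyltridec-1-ene (E/Z mixture) | CCCC[C@H](C)C[C@H](CC)CC(=CC)C[C@H](CC)C=C | intermediate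
14 | (E)-but-2-enal | C/C=C/C=O | starting material
15 | (2E,4S,8S,10S)-4,8-diethyl-6-ethylidene-10-methyltetradec-2-enal | CCCC[C@H](C)C[C@H](CC)CC(=CC)C[C@H](CC)/C=C/C=O | intermediate
16 | 2,3-dimethylbut-2-ene | CC(C)=C(C)C | starting material
17 | 2-hydroperoxy-2-methoxypropane | COC(C)(C)OO | intermediate
18 | (3S,4S,8S,10S)-4,8-diethyl-6-ethylidene-3-[(2-methoxypropan-2-yl)peroxy]-10-methyltetradecanal | CCCC[C@H](C)C[C@H](CC)CC(=CC)C[C@H](CC)[C@H](CC=O)OOC(C)(C)OC | intermediate
19 | (3S,4S,8S,10S)-4,8-diethyl-6-ethylidene-3-[(2-methoxypropan-2-yl)peroxy]-10-methyltetradecanoic acid | CCCC[C@H](C)C[C@H](CC)CC(=CC)C[C@H](CC)[C@H](CC(=O)O)OOC(C)(C)OC | intermediate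
20 | (3S,4S,8S,10S)-4,8-diethyl-6-ethylidene-3-hydroperoxy-10-methyltetradecanoic acid | CCCC[C@H](C)C[C@H](CC)CC(=CC)C[C@H](CC)[C@H](CC(=O)O)OO | intermediate
21 | 2-[(3S,4S,6S)-4,6-diethyl-6-[(2S,4S)-2-ethyl-4-methyloctyl]-1,2-dioxan-3-yl]acetic acid | CCCC[C@H](C)C[C@H](CC)C[C@@]1(CC)C[C@H](CC)[C@H](CC(=O)O)OO1 | target

**Totals**
Total step count: 11. Longest linear sequence: 9 steps (1, 2, 3, 5, 6, 7, 9, 10, 11).

**Three steps most likely to fail**

Step 6 (Wittig on an enolisable ketone with β-branches on both sides; may be slow or low-yielding). The fallback is a Peterson olefination and sets out from 11. Addition of 1-(trimethylsilyl)ethylmagnesium chloride in the presence of CeCl3 (THF, −78 °C) gives the β-hydroxysilane (3S,7S,9S)-3,7-diethyl-9-methyl-5-[1-(trimethylsilyl)ethyl]tridec-1-en-5-ol F1. Elimination with KH in THF then gives the ethylidene alkene, and the route is rejoined at 13.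

Step 9 (peroxy-Michael). Three things can go wrong: the β-peroxy enamine can close to an epoxide, γ-deprotonation to the dienamine can erode C4, and the catalyst may be mismatched with C4. The fallback abandons the pre-set C3 hydroperoxide and sets out from 13. Cross-metathesis with methyl acrylate (second-generation Hoveyda–Grubbs catalyst) gives methyl (2E,4S,8S,10S)-4,8-diethyl-6-ethylidene-10-methyltetradec-2-enoate F2. Mukaiyama–Isayama hydroperoxysilylation (Co(thd)2, O2, Et3SiH, thd = 2,2,6,6-tetramethylheptane-3,5-dionate) puts the peroxide on C6 and gives methyl (2E,4S,8S,10S)-4,6,8-triethyl-10-methyl-6-[(triethylsilyl)peroxy]tetradec-2-enoate F3 as both C6 epimers. TBAF followed by Et2NH in CF3CH2OH closes the ring by intramolecular peroxy-Michael addition to methyl 2-[(3S,4S,6S)-4,6-diethyl-6-[(2S,4S)-2-ethyl-4-methyloctyl]-1,2-dioxan-3-yl]acetate F4, which must be separated from its C3/C6 diastereomers by HPLC. LiOH in THF/H2O then gives the acid, and the route is rejoined at 21. This fallback is poorly stereoselective at C3 and C6.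

Step 11 (the proposed new ring closure). Risks are low facial selectivity at C6, capture of the cation by the carboxylic acid, and acid-induced loss or rearrangement of the secondary hydroperoxide (including peroxylactone formation). The fallback uses known cycloperoxymercuration and sets out from 20. Hg(OAc)2 with catalytic HClO4 in CH2Cl2 gives 2-[(3S,4S,6S)-6-[1-(acetoxymercurio)ethyl]-4-ethyl-6-[(2S,4S)-2-ethyl-4-methyloctyl]-1,2-dioxan-3-yl]acetic acid F5 together with its C6 epimer. Alkaline NaBH4 demercuration gives the dioxane acid and its C6 epimer (some epoxide by-product is expected), separated by HPLC; the route is rejoined at 21.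

**Further compounds**
F1 | step 6 | (3S,7S,9S)-3,7-diethyl-9-methyl-5-[1-(trimethylsilyl)ethyl]tridec-1-en-5-ol | CCCC[C@H](C)C[C@H](CC)CC(O)(C(C)[Si](C)(C)C)C[C@H](CC)C=C
F2 | step 9 | methyl (2E,4S,8S,10S)-4,8-diethyl-6-ethylidene-10-methyltetradec-2-enoate | CCCC[C@H](C)C[C@H](CC)CC(=CC)C[C@H](CC)/C=C/C(=O)OC
F3 | step 9 | methyl (2E,4S,8S,10S)-4,6,8-triethyl-10-methyl-6-[(triethylsilyl)peroxy]tetradec-2-enoate | CCCC[C@H](C)C[C@H](CC)CC(CC)(OO[Si](CC)(CC)CC)C[C@H](CC)/C=C/C(=O)OC
F4 | step 9 | methyl 2-[(3S,4S,6S)-4,6-diethyl-6-[(2S,4S)-2-ethyl-4-methyloctyl]-1,2-dioxan-3-yl]acetate | CCCC[C@H](C)C[C@H](CC)C[C@@]1(CC)C[C@H](CC)[C@H](CC(=O)OC)OO1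
F5 | step 11 | 2-[(3S,4S,6S)-6-[1-(acetoxymercurio)ethyl]-4-ethyl-6-[(2S,4S)-2-ethyl-4-methyloctyl]-1,2-dioxan-3-yl]acetic acid | CCCC[C@H](C)C[C@H](CC)C[C@@]1(C(C)[Hg]OC(C)=O)C[C@H](CC)[C@H](CC(=O)O)OO1
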